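## The problem

Target 22 is a flavone: a 5,7-dihydroxychromen-4-one (rings A and C) joined through the C2–C1' bond to a pentasubstituted benzene, ring B. Ring B carries four neighbouring oxygens at C2', C3', C4' and C5' and a single hydrogen at C6'. There is no stereocentre, so nothing has to be controlled or relayed. The only stereochemical element on the way is the geometry of an enol ether in one precursor, and it disappears when ring B becomes aromatic.

The difficulty is constitutional. Three of the four ring B oxygens are methyl ethers and only O3', flanked on both sides, is free. Each oxygen must therefore be introduced or unmasked on its own, and the 5- and 7-hydroxyls of ring A must be carried in a form that can be removed without touching aryl methyl ethers.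

The molecule does not tolerate rough treatment:
- the pyranone ring C opens when hydroxide or alkoxide attacks C2, and its C2–C3 double bond can be reduced;
- the tetraoxygenated ring B is easily oxidised towards a quinone;
- ether-cleaving Lewis acids would not distinguish the three methyl ethers from any protecting group on O3'.

The feature that allows a different approach is that O2' and O5' are para to each other and C6' is a CH. Ring B is therefore a 4-alkoxyphenol that can be assembled from a carbene carbon (C5'), an alkene (C4', C3'), carbon monoxide (C2') and a terminal alkyne (C1', C6'). Every oxygen then comes from a separate source.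

## Retrosynthesis

**22 from 21.** The three O–benzyl bonds at O5, O7 and O3' are cut last. Benzyl is chosen over silyl, acyl or alkyl alternatives because all three come off in one neutral hydrogenolysis that leaves aryl methyl ethers alone, and because benzyl cannot migrate between the adjacent O2' and O3' in the steps before. The forward reaction must spare the C2–C3 double bond of the flavone.

**21 from 20.** The O2'–methyl bond is cut next. Phenol 20 has exactly one free hydroxyl, so a plain O-methylation is all that is asked. This is the return on building ring B in a way that delivers O2' as the only free phenol.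

**20 from 8 and 18.** Three ring B bonds are cut: C5'–C6', C1'–C2' and C2'–C3'. This returns alkyne 8, the three-carbon alkenyl(methoxy)carbene complex 18, and one of its CO ligands.
- Against cutting C2–C1' or closing ring C late: those cuts need the intact pentasubstituted arene with O3' already differentiated, which is the real problem.
- Against the reversed benzannulation (carbene on the chromone, oxygenated alkyne): it would place the new hydroxyl on the wrong carbon.
- Gain: 8 contains only rings A and C, and 18 is acyclic with its three oxygens already distinguished as carbene methoxy (C5'), α-methoxy (C4') and β-benzyloxy (C3').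
- Demands on the forward reaction: one alkyne orientation (chromone next to the CO-derived carbon), CO insertion in preference to CO-free cyclisation, and conditions mild enough for the chromone.

**18 from 13 and 14.** The chromium–carbon bond is cut, leading back to acid 13 and chromium hexacarbonyl 14 through acid chloride 15, pentacarbonylchromate dianion 16 and acylchromate 17. The more usual route, an alkenyllithium added to 14, would need regioselective lithiation of a mixed dialkoxyethene in the presence of a benzyl ether, which is not credible. The acyl route takes the whole carbon skeleton and the alkene geometry from a stable acid.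

**13 from 9 and 10.** Acid 13 comes from ester 12 by saponification. Ester 12 is cut at C2–C3 (formyl Claisen condensation of methyl methoxyacetate 9 with methyl formate 10) and at the O–benzyl bond (O-alkylation of enolate 11). This places the benzyl group on the future O3' at the very start.

**8 from 7, 6 and 5.** The terminal alkyne carbon is removed, giving aldehyde 7 (one-carbon homologation forward). Aldehyde 7 comes from alcohol 6 by oxidation, and 6 from ester 5 by hydride reduction. This is preferred to a cross-coupling on a 2-halochromone, which is not a readily made compound in this series.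

**5 from 2 and 3; 2 from 1.** Ester 5 is cut at C2–C3 and O1–C2: Claisen condensation of ketone 2 with diethyl oxalate 3 gives diketo ester 4, which cyclises with loss of water. Ketone 2 is the dibenzyl ether of commercial 2',4',6'-trihydroxyacetophenone 1, whose chelated hydroxyl stays free to become O1.

## Roads not taken

**Alternative 1:** Rings A and C are both cut open, at O1–C2 and C6–C7. This leads to the acyclic methyl 4-acetyl-7-[3-(benzyloxy)-2,4,5-trimethoxyphenyl]-3,5-dioxohept-6-ynoate A2. Forward, base would fold A2: an enol oxygen adds to the ynone (6-endo, ring C) and the methyl ketone enolate condenses on the ester (ring A). The product is 2-[3-(benzyloxy)-2,4,5-trimethoxyphenyl]-5,7-dihydroxychromen-4-one A1, one hydrogenolysis away from 22.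
- Merits: two rings in one operation, no protection of the ring A hydroxyls, a single benzyl group to remove, no stoichiometric metal. On end-game economy it beats the chosen plan.
- Weak points: A2 is a triacylmethane with several enolisation modes. 5-exo attack on the ynone, aldol closure in place of Claisen closure, and retro-Claisen loss of an acyl group all compete, and A2 itself is laborious to assemble.
- Comparison: ring B must be brought in complete, so the differentiation of O3' among four neighbouring oxygens is left to classical arene chemistry. The chosen plan has one regiochemical question where this one has several, and it solves the ring B problem where this one postpones it.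

**Alternative 2:** Ring C is cut at O1–C8a. The precursor is 1-[3-(benzyloxy)-2,4,5-trimethoxyphenyl]-3-(2,4,6-trifluorophenyl)propane-1,3-dione A4. Its enolate oxygen displaces an ortho fluoride to give 2-[3-(benzyloxy)-2,4,5-trimethoxyphenyl]-5,7-difluorochromen-4-one A3.
- Merits: the ring closure is a well-behaved intramolecular aromatic substitution and is more dependable than any chromium benzannulation. A4 comes from one Claisen condensation, and the sequence is short.
- Weak points: two carbon–fluorine bonds of A3 must then be exchanged for oxygen, for example with benzyl alkoxide to reach 21. Alkoxides also attack C2 of the chromone, and the 5- and 7-fluorides differ in reactivity. Ring B again has to be made beforehand with O3' differentiated.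
- Comparison: in reliability of the key step this road is better. The chosen plan sets against it that ring A's oxygens are bought in place with 1, that no fluoride exchange on a base-sensitive chromone is needed, and that ring B is not made by stepwise substitution of an arene.

**Alternative 3:** Ring A is cut at four bonds (C8–C8a, C7–C8, C5–C6, C4a–C5). The precursors are 2-(2-diazoacetyl)-6-[3-(benzyloxy)-2,4,5-trimethoxyphenyl]-4H-pyran-4-one A6 and (ethynyloxy)triisopropylsilane A7. Forward, Wolff rearrangement of A6 gives a pyranonyl ketene, which adds A7. The resulting cyclobutenone opens (4π) and recloses (6π) to 2-[3-(benzyloxy)-2,4,5-trimethoxyphenyl]-5-hydroxy-7-(triisopropylsilyloxy)chromen-4-one A5.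
- Merits: a convergent benzannulation of a known reaction type, fully regiodefined, with O5 and O7 differentiated and no metal carbonyl.
- Weak points: the differentiation of O5 and O7 is not needed here. Ring A is the part of 22 that can be bought. A6 already contains ring B, so the hard part is untouched. A pyranone double bond as the vinyl partner is untested, and a diazo ketone and a siloxyalkyne must be handled.
- Comparison: both plans build a benzene ring from small pieces. This one spends the effort on the ring that needs none, and is longer; the chosen plan spends it on ring B, where each oxygen needs its own origin.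

Key step: step 9

Assumption: the O-benzylation in step 6 gives mainly the Z enol ether (benzyloxy trans to the ester), as is usual for β-alkoxyacrylates made this way; a minor E isomer would be separated at 12, and the geometry is erased when ring B aromatises.

## Route

Step 1
Reactants: 1 2',4',6'-trihydroxyacetophenone
Product: 2 1-[2,4-bis(benzyloxy)-6-hydroxyphenyl]ethan-1-one
Conditions: BnBr (2.1 equiv), K2CO3, DMF, rt
Reagents that add atoms: benzyl bromide, BrCc1ccccc1
Why: Williamson ether synthesis; the para hydroxyl and one ortho hydroxyl are alkylated, while the remaining ortho hydroxyl, hydrogen-bonded to the ketone, is the least nucleophilic and should stay free with two equivalents of bromide.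

Step 2
Reactants: 2 1-[2,4-bis(benzyloxy)-6-hydroxyphenyl]ethan-1-one; 3 diethyl oxalate
Product: 5 ethyl 5,7-bis(benzyloxy)-4-oxo-4H-chromene-2-carboxylate, via diketo ester 4 (not isolated)
Conditions: NaOEt, EtOH, reflux; then conc. HCl, EtOH, 70 °C
Reagents that add atoms: none
Why: Crossed Claisen condensation of the ketone enolate with the non-enolisable oxalate, then acid-catalysed attack of the phenol on the 2-keto group and dehydration (chromone-2-carboxylate synthesis); benzyl aryl ethers should tolerate the brief dilute acid in ethanol.

Step 3
Reactants: 5 ethyl 5,7-bis(benzyloxy)-4-oxo-4H-chromene-2-carboxylate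
Product: 6 5,7-bis(benzyloxy)-2-(hydroxymethyl)-4H-chromen-4-one
Conditions: NaBH4, MeOH/THF, 0 °C
Reagents that add atoms: none
Why: Chemoselective borohydride reduction; the ester on C2 is activated by the ring oxygen and the conjugated pyranone and is reduced in methanol, whereas the C4 carbonyl is a vinylogous ester and should be inert at 0 °C.

Step 4
Reactants: 6 5,7-bis(benzyloxy)-2-(hydroxymethyl)-4H-chromen-4-one
Product: 7 5,7-bis(benzyloxy)-4-oxo-4H-chromene-2-carbaldehyde
Conditions: Dess–Martin periodinane, CH2Cl2, rt
Reagents that add atoms: none
Why: Dess–Martin oxidation of a primary alcohol to the aldehyde under neutral, anhydrous conditions, which avoids over-oxidation and limits hydration of the electrophilic 2-formylchromone.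

Step 5
Reactants: 7 5,7-bis(benzyloxy)-4-oxo-4H-chromene-2-carbaldehyde
Product: 8 5,7-bis(benzyloxy)-2-ethynyl-4H-chromen-4-one
Conditions: dimethyl (1-diazo-2-oxopropyl)phosphonate, K2CO3, MeOH/THF, 0 °C to rt
Reagents that add atoms: dimethyl (1-diazo-2-oxopropyl)phosphonate, COP(=O)(OC)C(=[N+]=[N-])C(C)=O
Why: Ohira–Bestmann (Seyferth–Gilbert) homologation; methanolysis of the reagent gives the diazomethylphosphonate anion, which adds to the non-enolisable aldehyde, and loss of phosphate and N2 followed by a 1,2-hydrogen shift gives the terminal alkyne with only a weak base present.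

Step 6
Reactants: 9 methyl methoxyacetate; 10 methyl formate
Product: 12 methyl (Z)-3-(benzyloxy)-2-methoxyprop-2-enoate, via sodium formyl enolate 11 (not isolated)
Conditions: NaOMe, THF, 0 °C to rt; then BnBr, DMF, rt
Reagents that add atoms: benzyl bromide, BrCc1ccccc1
Why: Crossed Claisen condensation with a formate gives the stabilised formyl ester enolate, which in a dipolar aprotic solvent is alkylated on oxygen (Williamson-type enol ether formation, as in β-alkoxyacrylate synthesis); the extended enolate should place the benzyloxy group trans to the ester, which is the Z isomer.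

Step 7
Reactants: 12 methyl (Z)-3-(benzyloxy)-2-methoxyprop-2-enoate
Product: 13 (Z)-3-(benzyloxy)-2-methoxyprop-2-enoic acid
Conditions: LiOH, THF/H2O, rt; then 1 M HCl to pH 3, 0 °C
Reagents that add atoms: lithium hydroxide, [Li+].[OH-]
Why: Saponification of a methyl ester; the β-alkoxyacrylate reacts at the ester carbonyl under mild conditions, and the cold, weakly acidic work-up should spare the enol ether and its geometry.

Step 8
Reactants: 13 (Z)-3-(benzyloxy)-2-methoxyprop-2-enoic acid; 14 chromium hexacarbonyl, Cr(CO)6
Product: 18 pentacarbonyl[(Z)-3-(benzyloxy)-1,2-dimethoxyprop-2-en-1-ylidene]chromium, via acid chloride 15 (not isolated), via disodium pentacarbonylchromate 16 (not isolated), via sodium acylchromate 17 (not isolated)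
Conditions: 13, 1-chloro-N,N,2-trimethylprop-1-en-1-amine (1.0 equiv), CH2Cl2, 0 °C to rt; separately 14, sodium naphthalenide (NaC10H8, 2 equiv), THF, −78 °C; add 15, −78 to 0 °C; solvent to CH2Cl2, MeOTf, 0 °C
Reagents that add atoms: methyl trifluoromethanesulfonate, COS(=O)(=O)C(F)(F)F
Why: Acyl chromate route to Fischer carbene complexes; the acid chloride is made under neutral conditions with the chloroenamine, two-electron reduction of Cr(CO)6 gives the nucleophilic pentacarbonylchromate dianion, which is acylated at chromium, and the hard methylating agent alkylates the acyl oxygen. No organolithium is used, so the benzyl enol ether and the alkene geometry of 13 should be carried through.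

Step 9
Reactants: 8 5,7-bis(benzyloxy)-2-ethynyl-4H-chromen-4-one; 18 pentacarbonyl[(Z)-3-(benzyloxy)-1,2-dimethoxyprop-2-en-1-ylidene]chromium
Product: 20 5,7-bis(benzyloxy)-2-[3-(benzyloxy)-2-hydroxy-4,5-dimethoxyphenyl]-4H-chromen-4-one, via Cr(CO)3 arene complex 19 (not isolated)
Conditions: 18 (1.3 equiv), THF (0.05 M), 55 °C, argon; then air, MeCN, rt
Reagents that add atoms: none
Why: Proposed new method: thermal loss of one CO from 18 frees a site on chromium, the terminal alkyne of 8 inserts into the Cr=C bond with its CH carbon bonding to the carbene carbon (C5'–C6'), a CO ligand inserts to give a chromium-bound dienylketene (C1'–C2'), and ring B closes by thermal 6π electrocyclisation of the ketene carbon onto the benzyloxy-bearing alkene carbon (C2'–C3'), after which the C3' hydrogen shifts to oxygen and air releases the phenol from its Cr(CO)3 complex 19. The closest known reaction type is the Dötz benzannulation of alkenyl(alkoxy)carbene chromium complexes with terminal alkynes, which is established for α-alkoxyalkenyl carbenes but not for one that also carries a β-alkoxy group, nor for an alkyne conjugated to a chromone. No stereocentre is formed; the Z alkene only places the small hydrogen on the inside of the ring-closing triene. The step needs one regiochemical outcome, the chromone next to the CO-derived carbon, and this should follow from the steric preference in alkyne insertion that puts the substituted alkyne carbon on chromium, away from the carbene substituents. It also needs CO insertion to win over CO-free five-ring closure, which an alkenyl (not aryl) carbene, chromium as the metal and THF as solvent all favour. Donation from the β-benzyloxy group may slow CO loss, hence the moderate heating and the excess of 18.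

Step 10
Reactants: 20 5,7-bis(benzyloxy)-2-[3-(benzyloxy)-2-hydroxy-4,5-dimethoxyphenyl]-4H-chromen-4-one
Product: 21 5,7-bis(benzyloxy)-2-[3-(benzyloxy)-2,4,5-trimethoxyphenyl]-4H-chromen-4-one
Conditions: MeI, K2CO3, acetone, reflux
Reagents that add atoms: iodomethane, CI
Why: Williamson methylation of the only free hydroxyl; the phenoxide is flanked by the chromone and a benzyl ether, but methyl iodide is small and no other acidic site is present.

Step 11
Reactants: 21 5,7-bis(benzyloxy)-2-[3-(benzyloxy)-2,4,5-trimethoxyphenyl]-4H-chromen-4-one
Product: 22 5,7-dihydroxy-2-(3-hydroxy-2,4,5-trimethoxyphenyl)-4H-chromen-4-one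
Conditions: H2 (1 atm), Pd/C (10 wt%), EtOAc/MeOH, rt
Reagents that add atoms: none
Why: Catalytic hydrogenolysis of three benzyl aryl ethers in one neutral operation; aryl methyl ethers are inert and the C2–C3 bond of a flavone is reduced far more slowly than O–benzyl bonds are cleaved, so the reaction is stopped after three equivalents of H2.

## Compound list

1 | 2',4',6'-trihydroxyacetophenone | CC(=O)c1c(O)cc(O)cc1O | starting material
2 | 1-[2,4-bis(benzyloxy)-6-hydroxyphenyl]ethan-1-one | CC(=O)c1c(O)cc(OCc2ccccc2)cc1OCc1ccccc1 | intermediate
3 | diethyl oxalate | CCOC(=O)C(=O)OCC | starting material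
4 | ethyl 4-[2,4-bis(benzyloxy)-6-hydroxyphenyl]-2,4-dioxobutanoate | CCOC(=O)C(=O)CC(=O)c1c(O)cc(OCc2ccccc2)cc1OCc1ccccc1 | intermediate (not isolated)
5 | ethyl 5,7-bis(benzyloxy)-4-oxo-4H-chromene-2-carboxylate | CCOC(=O)c1cc(=O)c2c(OCc3ccccc3)cc(OCc3ccccc3)cc2o1 | intermediate
6 | 5,7-bis(benzyloxy)-2-(hydroxymethyl)-4H-chromen-4-one | OCc1cc(=O)c2c(OCc3ccccc3)cc(OCc3ccccc3)cc2o1 | intermediate
7 | 5,7-bis(benzyloxy)-4-oxo-4H-chromene-2-carbaldehyde | O=Cc1cc(=O)c2c(OCc3ccccc3)cc(OCc3ccccc3)cc2o1 | intermediate
8 | 5,7-bis(benzyloxy)-2-ethynyl-4H-chromen-4-one | C#Cc1cc(=O)c2c(OCc3ccccc3)cc(OCc3ccccc3)cc2o1 | intermediate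
9 | methyl methoxyacetate | COCC(=O)OC | starting material
10 | methyl formate | COC=O | starting material
11 | sodium (Z)-2,3-dimethoxy-3-oxoprop-1-en-1-olate | COC(=O)/C(OC)=C/[O-].[Na+] | intermediate (not isolated)
12 | methyl (Z)-3-(benzyloxy)-2-methoxyprop-2-enoate | COC(=O)/C(OC)=C/OCc1ccccc1 | intermediate
13 | (Z)-3-(benzyloxy)-2-methoxyprop-2-enoic acid | OC(=O)/C(OC)=C/OCc1ccccc1 | intermediate
14 | chromium hexacarbonyl, Cr(CO)6 | O=C=[Cr](=C=O)(=C=O)(=C=O)(=C=O)=C=O | starting material
15 | (Z)-3-(benzyloxy)-2-methoxyprop-2-enoyl chloride | O=C(Cl)/C(OC)=C/OCc1ccccc1 | intermediate (not isolated)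
16 | disodium pentacarbonylchromate, Na2Cr(CO)5 | [Na+].[Na+].O=C=[Cr-2](=C=O)(=C=O)(=C=O)=C=O | intermediate (not isolated)
17 | sodium pentacarbonyl[(Z)-3-(benzyloxy)-2-methoxyprop-2-enoyl]chromate | [Na+].O=C(/C(OC)=C/OCc1ccccc1)[Cr-](=C=O)(=C=O)(=C=O)(=C=O)=C=O | intermediate (not isolated)
18 | pentacarbonyl[(Z)-3-(benzyloxy)-1,2-dimethoxyprop-2-en-1-ylidene]chromium | COC(=[Cr](=C=O)(=C=O)(=C=O)(=C=O)=C=O)/C(OC)=C/OCc1ccccc1 | intermediate
19 | tricarbonyl(η6-arene)chromium complex of 20, Cr(CO)3 bound to ring B (SMILES written as arene plus Cr(CO)3 fragment) | COc1cc(-c2cc(=O)c3c(OCc4ccccc4)cc(OCc4ccccc4)cc3o2)c(O)c(OCc2ccccc2)c1OC.O=C=[Cr](=C=O)=C=O | intermediate (not isolated)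
20 | 5,7-bis(benzyloxy)-2-[3-(benzyloxy)-2-hydroxy-4,5-dimethoxyphenyl]-4H-chromen-4-one | COc1cc(-c2cc(=O)c3c(OCc4ccccc4)cc(OCc4ccccc4)cc3o2)c(O)c(OCc2ccccc2)c1OC | intermediate
21 | 5,7-bis(benzyloxy)-2-[3-(benzyloxy)-2,4,5-trimethoxyphenyl]-4H-chromen-4-one | COc1cc(-c2cc(=O)c3c(OCc4ccccc4)cc(OCc4ccccc4)cc3o2)c(OC)c(OCc2ccccc2)c1OC | intermediate
22 | 5,7-dihydroxy-2-(3-hydroxy-2,4,5-trimethoxyphenyl)-4H-chromen-4-one (5,7,3'-trihydroxy-2',4',5'-trimethoxyflavone) | COc1cc(-c2cc(=O)c3c(O)cc(O)cc3o2)c(OC)c(O)c1OC | target

## Step count and risks

Total: 11 steps. Longest linear sequence: 8 steps (steps 1–5, then 9–11). The carbene arm is steps 6–8.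

**Step 9 (key step, proposed new method).**
- What may go wrong: the β-benzyloxy group makes 18 a push–pull carbene, so CO dissociation may be too slow at temperatures the complex survives. After alkyne insertion the electron-rich vinylcarbene may cyclise without taking up CO (five-membered-ring products) and so fail to form the ketene. The electron-poor ynenone 8 may also oligomerise or insert twice.
- Fallback (known chemistry, from 2, returning at 21): ring B is brought in ready-made.
  - Purchased 2,6-dimethoxyphenol F1 is benzylated (BnBr, K2CO3) to 2-(benzyloxy)-1,3-dimethoxybenzene F2.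
  - Vilsmeier formylation (POCl3, DMF) para to a methoxy group gives 3-(benzyloxy)-2,4-dimethoxybenzaldehyde F3.
  - Bromination (NBS, MeCN) at the position ortho and para to the two methoxy groups gives 3-(benzyloxy)-5-bromo-2,4-dimethoxybenzaldehyde F4.
  - Copper-catalysed exchange with methoxide (NaOMe, CuBr, DMF/MeOH) gives 3-(benzyloxy)-2,4,5-trimethoxybenzaldehyde F5.
  - Claisen–Schmidt condensation of F5 with 2 (KOH, EtOH) gives (E)-1-[2,4-bis(benzyloxy)-6-hydroxyphenyl]-3-[3-(benzyloxy)-2,4,5-trimethoxyphenyl]prop-2-en-1-one F6.
  - Oxidative cyclisation (catalytic I2, DMSO, 120 °C) gives 21.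

**Step 8.**
- What may go wrong: the strongly reducing pentacarbonylchromate dianion may transfer electrons to the β-alkoxyacryloyl chloride or add in conjugate fashion with loss of benzyloxide, where acyl substitution is wanted. The acid chloride may also lose its geometry or decompose before it is used.
- Fallback (from 14, returning at 18): the carbene is built on the metal.
  - Purchased tributyl(methoxymethyl)stannane F7 and n-BuLi (THF, −78 °C) give (methoxymethyl)lithium F8.
  - F8 adds to 14 to give lithium pentacarbonyl(methoxyacetyl)chromate F9.
  - MeOTf converts F9 into pentacarbonyl(1,2-dimethoxyethylidene)chromium F10.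
  - The acidic α-CH2 of F10 is deprotonated (n-BuLi, −78 °C) and formylated with ethyl formate to give the lithium enolate of pentacarbonyl(1,2-dimethoxy-3-oxopropylidene)chromium F11.
  - O-Benzylation of F11 with benzyl trifluoromethanesulfonate gives 18. This last alkylation is itself less secure than the methylation of an acylchromate.

**Step 5.**
- What may go wrong: methoxide may attack the pyranone at C2 and open ring C, or methanol may add in 1,6-fashion to the ynenone as it forms.
- Fallback (from 2, returning at 8): the alkyne is carried in from the start and the chromone is closed around it.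
  - The free phenol of 2 is esterified (DCC, DMAP) with purchased 3-(triisopropylsilyl)prop-2-ynoic acid F12 to give 2-acetyl-3,5-bis(benzyloxy)phenyl 3-(triisopropylsilyl)prop-2-ynoate F13.
  - Baker–Venkataraman acyl shift (NaH, THF) gives 1-[2,4-bis(benzyloxy)-6-hydroxyphenyl]-5-(triisopropylsilyl)pent-4-yne-1,3-dione F14.
  - Acid cyclodehydration (TsOH, toluene) gives 5,7-bis(benzyloxy)-2-[(triisopropylsilyl)ethynyl]-4H-chromen-4-one F15.
  - Buffered desilylation (TBAF, AcOH, THF) gives 8.

**Step 6.**
- What may go wrong: C-benzylation of the ambident enolate may compete with O-benzylation, and the enol ether may form as a mixture of geometric isomers.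
- Fallback (from 11, returning at 12): the enolate is O-methylated with the hard electrophile dimethyl sulfate (DMF) to give methyl (Z)-2,3-dimethoxyprop-2-enoate F16. The β-methoxy group is then exchanged for benzyloxy by acid-catalysed addition–elimination with benzyl alcohol (pyridinium p-toluenesulfonate, toluene, removal of methanol) to give 12.

## Further compounds

F1 | step 9 | 2,6-dimethoxyphenol (purchased) | COc1cccc(OC)c1O
F2 | step 9 | 2-(benzyloxy)-1,3-dimethoxybenzene | COc1cccc(OC)c1OCc1ccccc1
F3 | step 9 | 3-(benzyloxy)-2,4-dimethoxybenzaldehyde | COc1ccc(C=O)c(OC)c1OCc1ccccc1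
F4 | step 9 | 3-(benzyloxy)-5-bromo-2,4-dimethoxybenzaldehyde | COc1c(Br)cc(C=O)c(OC)c1OCc1ccccc1
F5 | step 9 | 3-(benzyloxy)-2,4,5-trimethoxybenzaldehyde | COc1cc(C=O)c(OC)c(OCc2ccccc2)c1OC
F6 | step 9 | (E)-1-[2,4-bis(benzyloxy)-6-hydroxyphenyl]-3-[3-(benzyloxy)-2,4,5-trimethoxyphenyl]prop-2-en-1-one | COc1cc(/C=C/C(=O)c2c(O)cc(OCc3ccccc3)cc2OCc2ccccc2)c(OC)c(OCc2ccccc2)c1OC
F7 | step 8 | tributyl(methoxymethyl)stannane (purchased) | CCCC[Sn](CCCC)(CCCC)COC
F8 | step 8 | (methoxymethyl)lithium | [Li]COC
F9 | step 8 | lithium pentacarbonyl(methoxyacetyl)chromate | [Li+].COCC(=O)[Cr-](=C=O)(=C=O)(=C=O)(=C=O)=C=O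
F10 | step 8 | pentacarbonyl(1,2-dimethoxyethylidene)chromium | COCC(OC)=[Cr](=C=O)(=C=O)(=C=O)(=C=O)=C=O
F11 | step 8 | lithium enolate of pentacarbonyl(1,2-dimethoxy-3-oxopropylidene)chromium | COC(=[Cr](=C=O)(=C=O)(=C=O)(=C=O)=C=O)/C(OC)=C/[O-].[Li+]
F12 | step 5 | 3-(triisopropylsilyl)prop-2-ynoic acid (purchased) | CC(C)[Si](C#CC(=O)O)(C(C)C)C(C)C
F13 | step 5 | 2-acetyl-3,5-bis(benzyloxy)phenyl 3-(triisopropylsilyl)prop-2-ynoate | CC(=O)c1c(OCc2ccccc2)cc(OCc2ccccc2)cc1OC(=O)C#C[Si](C(C)C)(C(C)C)C(C)C
F14 | step 5 | 1-[2,4-bis(benzyloxy)-6-hydroxyphenyl]-5-(triisopropylsilyl)pent-4-yne-1,3-dione | O=C(CC(=O)C#C[Si](C(C)C)(C(C)C)C(C)C)c1c(O)cc(OCc2ccccc2)cc1OCc1ccccc1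
F15 | step 5 | 5,7-bis(benzyloxy)-2-[(triisopropylsilyl)ethynyl]-4H-chromen-4-one | CC(C)[Si](C#Cc1cc(=O)c2c(OCc3ccccc3)cc(OCc3ccccc3)cc2o1)(C(C)C)C(C)C
F16 | step 6 | methyl (Z)-2,3-dimethoxyprop-2-enoate | COC(=O)/C(OC)=C/OC
A1 | alternative 1 | 2-[3-(benzyloxy)-2,4,5-trimethoxyphenyl]-5,7-dihydroxychromen-4-one | COc1cc(-c2cc(=O)c3c(O)cc(O)cc3o2)c(OC)c(OCc2ccccc2)c1OC
A2 | alternative 1 | methyl 4-acetyl-7-[3-(benzyloxy)-2,4,5-trimethoxyphenyl]-3,5-dioxohept-6-ynoate | CC(=O)C(C(=O)C#Cc1cc(OC)c(OC)c(OCc2ccccc2)c1OC)C(=O)CC(=O)OC
A3 | alternative 2 | 2-[3-(benzyloxy)-2,4,5-trimethoxyphenyl]-5,7-difluorochromen-4-one | COc1cc(-c2cc(=O)c3c(F)cc(F)cc3o2)c(OC)c(OCc2ccccc2)c1OC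
A4 | alternative 2 | 1-[3-(benzyloxy)-2,4,5-trimethoxyphenyl]-3-(2,4,6-trifluorophenyl)propane-1,3-dione | COc1cc(C(=O)CC(=O)c2c(F)cc(F)cc2F)c(OC)c(OCc2ccccc2)c1OC
A5 | alternative 3 | 2-[3-(benzyloxy)-2,4,5-trimethoxyphenyl]-5-hydroxy-7-(triisopropylsilyloxy)chromen-4-one | COc1cc(-c2cc(=O)c3c(O)cc(O[Si](C(C)C)(C(C)C)C(C)C)cc3o2)c(OC)c(OCc2ccccc2)c1OC
A6 | alternative 3 | 2-(2-diazoacetyl)-6-[3-(benzyloxy)-2,4,5-trimethoxyphenyl]-4H-pyran-4-one | [N-]=[N+]=CC(=O)c1cc(=O)cc(-c2cc(OC)c(OC)c(OCc3ccccc3)c2OC)o1
A7 | alternative 3 | (ethynyloxy)triisopropylsilane | C#CO[Si](C(C)C)(C(C)C)C(C)C
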